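**Retrosynthetic overview**

1. Target 30 comes from furanone alcohol 27 by late isovaleroylation at O9 and desilylation at O15.
2. Key disconnection of 27: C2=C3 and O–C10 are cut together, giving the acyclic seco compound 23 (C3 as S-2-cyanoethyl thioester, C1 as chloromethyl ketone, C9–C10 cis-epoxide). Forward, an S-bridged eleven-membered thiolactone loses sulfur (ring contraction to the ten-membered carbocycle) and the C3 enolate oxygen opens the epoxide at C10.
3. Enabling feature: in the 3(2H)-furanone ring O–C3=C2–C1(=O)–C10, the C3/C2/C1 unit is a vinylogous ester, i.e. a masked 1,3-diketone with C3 at the carboxyl level and C2 between two carbonyls. Quaternary C10 is an α-keto carbon next to oxygenated C9, so a C9–C10 epoxide is its leaving group and delivers the C9 hydroxyl.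
4. 23 comes from a Barbier union at C7–C8 of bromobutenolide 8 (C4–C7, C11–C13, C15) with epoxy aldehyde 15 (C8–C10, C14, C1, C2), followed by Mitsunobu methacryloylation at C8 and hydroxycarbonylation of the C4 iodide (adds C3).
5. Ring order: butenolide (metathesis) and epoxide first, α-methylene lactone on Barbier coupling, then thiolactone → carbocycle and furanone in the key step.

Key step: step 17

Remark: germacrane numbering of the target is used throughout (C1 ketone, C2=C3, C4=C5, O6 lactone, O8 methacrylate, O9 isovalerate, C10 quaternary, C11–C13 methylene lactone, C14 methyl, C15 CH2OH). The temporary carbinol at C1 in 11–16, 18–22 is assumed to be carried as both epimers, which converge on oxidation in step 16, so its SMILES carries no descriptor.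

Step 1
Reactants: 1 tert-butyldimethyl(prop-2-yn-1-yloxy)silane; 2 acrolein
Product: 3 racemic enynol
Conditions: n-BuLi, THF, −78 °C; then 2, −78 °C
Reagents that add atoms: none
Why: 1,2-addition of a lithium acetylide to an enal (carbonyl alkynylation) at low temperature should give the racemic vinyl alkynyl carbinol that holds C4–C7 and C15.

Step 2
Reactants: 3 racemic enynol
Product: 4 (3S)-enynol
Conditions: Ti(OiPr)4 (0.2 equiv), L-(+)-diisopropyl tartrate (0.25 equiv), t-BuOOH (0.6 equiv), 4 Å MS, CH2Cl2, −20 °C
Reagents that add atoms: none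
Why: Sharpless kinetic resolution: with the L-(+)-tartrate the (3R)-alcohol should be epoxidised at its vinyl group much faster, leaving the (3S)-alcohol (C6 of the target) in high ee.

Step 3
Reactants: 4 (3S)-enynol
Product: 5 (Z)-iodo dienol
Conditions: NaAlH2(OCH2CH2OMe)2, THF, 0 °C; then I2, −78 °C
Reagents that add atoms: iodine, II
Why: hydroxyl-directed trans-hydroalumination of the propargylic alcohol places aluminium on C4 cis to C6, and iododealumination with retention should give the (Z)-vinyl iodide that fixes the C4=C5 geometry.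

Step 4
Reactants: 5 (Z)-iodo dienol; 6 2-(bromomethyl)prop-2-enoic acid
Product: 7 bromomethylacrylate ester
Conditions: DCC, DMAP (cat.), CH2Cl2, 0 °C
Reagents that add atoms: none
Why: Steglich esterification of the secondary alcohol should proceed with retention at C6.

Step 5
Reactants: 7 bromomethylacrylate ester
Product: 8 bromobutenolide
Conditions: second-generation Grubbs catalyst (5 mol %), CH2Cl2, 40 °C
Reagents that add atoms: none
Why: ring-closing metathesis between the vinyl group and the acrylate should close the butenolide (C6, C7, C11, C12), the trisubstituted iodoalkene being inert.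

Step 6
Reactants: 9 3-methylfuran-2(5H)-one
Product: 11 (Z)-chloro diol, via chloromethyl hemiketal 10 (not isolated)
Conditions: ICH2Cl, MeLi·LiBr, THF, −78 °C; then MeOH, CeCl3·7H2O, NaBH4, −78 to 0 °C
Reagents that add atoms: chloroiodomethane, ClCI
Why: chloromethyllithium (carbenoid homologation) should add once to the lactone carbonyl and Luche 1,2-reduction of the ring-opened enone should give the diol, whose Z geometry (C8 cis to C1) is inherited from the ring; the new C1 carbinol is racemic and is removed in step 16.

Step 7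
Reactants: 11 (Z)-chloro diol
Product: 12 bis-TES ether
Conditions: Et3SiCl, imidazole, CH2Cl2, 0 °C to rt
Reagents that add atoms: chlorotriethylsilane, CC[Si](Cl)(CC)CC
Why: exhaustive silylation of both hydroxyls (silyl ether formation) is routine.

Step 8
Reactants: 12 bis-TES ether
Product: 13 primary allylic alcohol
Conditions: PPTS (cat.), MeOH/CH2Cl2, −10 °C
Reagents that add atoms: none
Why: acid-catalysed methanolysis (selective silyl ether solvolysis) should remove the unhindered primary allylic TES group much faster than the secondary one beside the fully substituted alkene carbon.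

Step 9
Reactants: 13 primary allylic alcohol
Product: 14 epoxy alcohol
Conditions: Ti(OiPr)4 (10 mol %), D-(−)-diisopropyl tartrate (12 mol %), t-BuOOH, 4 Å MS, CH2Cl2, −20 °C
Reagents that add atoms: tert-butyl hydroperoxide, CC(C)(C)OO
Why: Sharpless asymmetric epoxidation: the D-(−)-tartrate should set C9 and C10 by reagent control as the (2R,3R)-epoxide, and the Z-alkene makes it the cis-epoxide (C8 and C1 on the same side).

Step 10
Reactants: 14 epoxy alcohol
Product: 15 epoxy aldehyde
Conditions: Dess–Martin periodinane, NaHCO3, CH2Cl2, 0 °C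
Reagents that add atoms: none
Why: buffered Dess–Martin oxidation should give the aldehyde at C8 without touching the epoxide or silyl ether.

Step 11
Reactants: 8 bromobutenolide; 15 epoxy aldehyde
Product: 16 8R alcohol
Conditions: In powder (1.5 equiv), THF/H2O 1:1, rt
Reagents that add atoms: none
Why: Barbier allylation: the allylindium should attack through its γ-carbon C7 on the butenolide face anti to the C6 side chain (C7 trans to C6, exocyclic methylene formed), and a closed six-membered chair with the aldehyde residue equatorial, matched with attack anti to the epoxide C–O bond, should set C8 as the erythro 8R alcohol.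

Step 12
Reactants: 16 8R alcohol; 17 methacrylic acid
Product: 18 8S methacrylate
Conditions: PPh3, DIAD, toluene, 0 °C to rt
Reagents that add atoms: none
Why: Mitsunobu esterification should install the methacrylate with SN2 inversion at C8, turning the erythro epoxy alcohol into the threo 8S ester of the target.

Step 13
Reactants: 18 8S methacrylate
Product: 19 (Z)-carboxylic acid
Conditions: Pd(OAc)2 (5 mol %), Xantphos (6 mol %), CO (1 atm), H2O, i-Pr2NEt, DMF, 45 °C
Reagents that add atoms: carbon monoxide, [C-]#[O+]; water, O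
Why: palladium-catalysed hydroxycarbonylation: zerovalent palladium should insert only into the vinyl C–I bond and deliver C3 as the acid with retention of the alkene geometry (C3 cis to C6).

Step 14
Reactants: 19 (Z)-carboxylic acid
Product: 21 S-2-cyanoethyl thioester, via acid chloride 20 (not isolated)
Conditions: 1-chloro-N,N,2-trimethylprop-1-en-1-amine, CH2Cl2, 0 °C; then HSCH2CH2CN, pyridine, −20 °C
Reagents that add atoms: 3-mercaptopropionitrile, N#CCCS
Why: neutral acid chloride formation and thiol acylation (thioesterification) should give the base-releasable thioacid precursor, pyridine being too weak a base to start thiol conjugate addition to the methylene lactone.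

Step 15
Reactants: 21 S-2-cyanoethyl thioester
Product: 22 chlorohydrin
Conditions: HF·pyridine, pyridine, THF, 0 °C
Reagents that add atoms: none
Why: buffered fluoride desilylation should cleave the TES ether at O1 selectively in the presence of the TBS ether at O15.

Step 16
Reactants: 22 chlorohydrin
Product: 23 seco chloroketone
Conditions: Dess–Martin periodinane, NaHCO3, CH2Cl2, 0 °C to rt
Reagents that add atoms: none
Why: Dess–Martin oxidation should convert the chlorohydrin into the α-chloroketone and erase the temporary C1 stereocentre.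

Step 17
Reactants: 23 seco chloroketone
Product: 27 furanone alcohol, via thioacid 24 (not isolated), via thiolactone 25 (not isolated), via macrocyclic diketone 26 (not isolated)
Conditions: DBU (4 equiv), MeCN (1 mM, slow addition of 23), 0 °C to rt; then LiOTf, P(OEt)3, 50 °C
Reagents that add atoms: none
Why: Proposed new method: DBU should first unmask thiocarboxylate 24 by E1cB loss of acrylonitrile, and its sulfur displaces the α-keto chloride at C2 (11-exo-tet, helped by the cis-alkene and cis-epoxide turns) to give thiolactone 25; deprotonation at C2, 3-exo-trig attack on the thioester carbonyl C3 and sulfur transfer from the thiirane to P(OEt)3 then contract the eleven-membered ring to the ten-membered 1,3-diketone 26 with the new C2–C3 bond, and the enolate oxygen on C3 opens the epoxide at C10 (5-exo-tet), which closes the furanone (O–C10, C2=C3) and frees the C9 hydroxyl. The closest known chemistry is the Eschenmoser sulfide contraction of S-(2-oxoalkyl) thiocarboxylates to 1,3-diketones together with the cyclisation of 4,5-epoxy-1,3-diketones to 2-(1-hydroxyalkyl)-3(2H)-furanones; their fusion into one ring-contracting cascade on a macrocycle is the new part. The only new stereocentre, quaternary C10, is set by stereospecific SN2 inversion of the (9R,10R)-cis-epoxide from step 9, so it is tied to C9. The step needs O-attack at C10 rather than 6-endo attack at C9: C10 is an activated α-keto carbon on the favoured 5-exo trajectory, while C9 is shielded and deactivated by the C8 acyloxy group, and C2 cannot alkylate C10 without forming a cyclopropane. Chemoselectivity over the three Michael acceptors rests on the much faster, irreversible S-alkylation by the chloroketone, and the phosphite is added only after the chloride is consumed so that no Perkow reaction can occur.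

Step 18
Reactants: 27 furanone alcohol; 28 isovaleric anhydride
Product: 29 O15-TBS ether of the target
Conditions: DMAP, Et3N, CH2Cl2, 0 °C to rt
Reagents that add atoms: none
Why: DMAP-catalysed acylation of the only free hydroxyl (O9) should install the isovalerate with retention at C9.

Step 19
Reactants: 29 O15-TBS ether of the target
Product: 30 CNP0552093.1
Conditions: HF·pyridine, pyridine, THF, 0 °C to rt
Reagents that add atoms: none
Why: buffered fluoride desilylation of the primary allylic TBS ether should release the C15 alcohol without touching the esters or the Michael acceptors.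

**Compound list**

1 | tert-butyldimethyl(prop-2-yn-1-yloxy)silane | C#CCO[Si](C)(C)C(C)(C)C | starting material
2 | acrolein (prop-2-enal) | C=CC=O | starting material
3 | rac-6-[(tert-butyldimethylsilyl)oxy]hex-1-en-4-yn-3-ol | C=CC(O)C#CCO[Si](C)(C)C(C)(C)C | intermediate
4 | (3S)-6-[(tert-butyldimethylsilyl)oxy]hex-1-en-4-yn-3-ol | C=C[C@H](O)C#CCO[Si](C)(C)C(C)(C)C | intermediate
5 | (3S,4Z)-6-[(tert-butyldimethylsilyl)oxy]-5-iodohexa-1,4-dien-3-ol | C=C[C@H](O)/C=C(\I)CO[Si](C)(C)C(C)(C)C | intermediate
6 | 2-(bromomethyl)prop-2-enoic acid | OC(=O)C(=C)CBr | starting material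
7 | (3S,4Z)-6-[(tert-butyldimethylsilyl)oxy]-5-iodohexa-1,4-dien-3-yl 2-(bromomethyl)prop-2-enoate | C=C[C@H](OC(=O)C(=C)CBr)/C=C(\I)CO[Si](C)(C)C(C)(C)C | intermediate
8 | (5S)-3-(bromomethyl)-5-[(1Z)-3-[(tert-butyldimethylsilyl)oxy]-2-iodoprop-1-en-1-yl]furan-2(5H)-one | BrCC1=C[C@@H](/C=C(\I)CO[Si](C)(C)C(C)(C)C)OC1=O | intermediate
9 | 3-methylfuran-2(5H)-one | CC1=CCOC1=O | starting material
10 | 2-(chloromethyl)-3-methyl-2,5-dihydrofuran-2-ol (present as its lithium alkoxide) | CC1=CCOC1(O)CCl | intermediate (not isolated)
11 | (3Z)-1-chloro-3-methylpent-3-ene-2,5-diol, racemic | OC/C=C(C)\C(O)CCl | intermediate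
12 | (3Z)-1-chloro-3-methyl-2,5-bis[(triethylsilyl)oxy]pent-3-ene, racemic | CC[Si](CC)(CC)OC/C=C(C)\C(O[Si](CC)(CC)CC)CCl | intermediate
13 | (2Z)-5-chloro-3-methyl-4-[(triethylsilyl)oxy]pent-2-en-1-ol, racemic | OC/C=C(C)\C(O[Si](CC)(CC)CC)CCl | intermediate
14 | [(2R,3R)-3-{2-chloro-1-[(triethylsilyl)oxy]ethyl}-3-methyloxiran-2-yl]methanol, cis-epoxide, both side-chain epimers | OC[C@H]1O[C@@]1(C)C(O[Si](CC)(CC)CC)CCl | intermediate
15 | (2S,3R)-3-{2-chloro-1-[(triethylsilyl)oxy]ethyl}-3-methyloxirane-2-carbaldehyde, cis-epoxide, both side-chain epimers | O=C[C@H]1O[C@@]1(C)C(O[Si](CC)(CC)CC)CCl | intermediate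
16 | Barbier adduct: trans-α-methylene-γ-lactone with (Z)-2-iodo-3-(TBS-oxy)propenyl at C6 and, at C7, the free 8-hydroxy, 9,10-cis-epoxy, 1-OTES, 2-chloro side chain; 6S,7R,8R,9R,10R | I/C(CO[Si](C)(C)C(C)(C)C)=C\[C@H]1OC(=O)C(=C)[C@@H]1[C@@H](O)[C@H]2O[C@@]2(C)C(O[Si](CC)(CC)CC)CCl | intermediate
17 | methacrylic acid | CC(=C)C(O)=O | starting material
18 | 8-O-methacrylate of the C8 epimer of 16 (inverted at C8); 6S,7S,8S,9R,10R | I/C(CO[Si](C)(C)C(C)(C)C)=C\[C@H]1OC(=O)C(=C)[C@@H]1[C@H](OC(=O)C(C)=C)[C@H]2O[C@@]2(C)C(O[Si](CC)(CC)CC)CCl | intermediate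
19 | (Z)-C3 carboxylic acid (iodide of 18 replaced by CO2H, cis to C6); 6R,7S,8S,9R,10R | OC(=O)/C(CO[Si](C)(C)C(C)(C)C)=C\[C@H]1OC(=O)C(=C)[C@@H]1[C@H](OC(=O)C(C)=C)[C@H]2O[C@@]2(C)C(O[Si](CC)(CC)CC)CCl | intermediate
20 | C3 acid chloride of 19 | ClC(=O)/C(CO[Si](C)(C)C(C)(C)C)=C\[C@H]1OC(=O)C(=C)[C@@H]1[C@H](OC(=O)C(C)=C)[C@H]2O[C@@]2(C)C(O[Si](CC)(CC)CC)CCl | intermediate (not isolated)
21 | C3 S-(2-cyanoethyl) thioester of 19; 6R,7S,8S,9R,10R | N#CCCSC(=O)/C(CO[Si](C)(C)C(C)(C)C)=C\[C@H]1OC(=O)C(=C)[C@@H]1[C@H](OC(=O)C(C)=C)[C@H]2O[C@@]2(C)C(O[Si](CC)(CC)CC)CCl | intermediate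
22 | chlorohydrin: 21 with free 1-OH (both C1 epimers); 6R,7S,8S,9R,10S (C10 descriptor changes by CIP priority only) | N#CCCSC(=O)/C(CO[Si](C)(C)C(C)(C)C)=C\[C@H]1OC(=O)C(=C)[C@@H]1[C@H](OC(=O)C(C)=C)[C@H]2O[C@@]2(C)C(O)CCl | intermediate
23 | seco chloroketone: C3 S-(2-cyanoethyl) thioester, C1 chloromethyl ketone, 9,10-cis-epoxide, 8-O-methacrylate, 15-OTBS; 6R,7S,8S,9R,10R | N#CCCSC(=O)/C(CO[Si](C)(C)C(C)(C)C)=C\[C@H]1OC(=O)C(=C)[C@@H]1[C@H](OC(=O)C(C)=C)[C@H]2O[C@@]2(C)C(=O)CCl | intermediate
24 | C3 thioacid of 23 (present as DBU thiocarboxylate) | SC(=O)/C(CO[Si](C)(C)C(C)(C)C)=C\[C@H]1OC(=O)C(=C)[C@@H]1[C@H](OC(=O)C(C)=C)[C@H]2O[C@@]2(C)C(=O)CCl | intermediate (not isolated)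
25 | eleven-membered thiolactone, ring C3(=O)–S–C2–C1(=O)–C10–C9–C8–C7–C6–C5=C4; 6R,7S,8S,9R,10R | S3C(=O)/C(CO[Si](C)(C)C(C)(C)C)=C\[C@H]1OC(=O)C(=C)[C@@H]1[C@H](OC(=O)C(C)=C)[C@H]2O[C@@]2(C)C(=O)C3 | intermediate (not isolated)
26 | ten-membered 1,3-diketone (C1 and C3 ketones, C2 methylene) with 9,10-epoxide (present as enolate); 6R,7S,8S,9R,10R | O=C3/C(CO[Si](C)(C)C(C)(C)C)=C\[C@H]1OC(=O)C(=C)[C@@H]1[C@H](OC(=O)C(C)=C)[C@H]2O[C@@]2(C)C(=O)C3 | intermediate (not isolated)
27 | furanone alcohol: target skeleton with free 9-OH, 8-O-methacrylate, 15-OTBS; 6R,7S,8S,9R,10S | C=C(C)C(=O)O[C@H]1[C@H]2C(=C)C(=O)O[C@@H]2/C=C(/CO[Si](C)(C)C(C)(C)C)C2=CC(=O)[C@@](C)(O2)[C@@H]1O | intermediate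
28 | isovaleric anhydride (3-methylbutanoic anhydride) | CC(C)CC(=O)OC(=O)CC(C)C | starting material
29 | 15-O-TBS ether of the target; 6R,7S,8S,9R,10S | C=C(C)C(=O)O[C@H]1[C@H]2C(=C)C(=O)O[C@@H]2/C=C(/CO[Si](C)(C)C(C)(C)C)C2=CC(=O)[C@@](C)(O2)[C@@H]1OC(=O)CC(C)C | intermediate
30 | CNP0552093.1; 4Z,6R,7S,8S,9R,10S | C=C(C)C(=O)O[C@H]1[C@H]2C(=C)C(=O)O[C@@H]2/C=C(/CO)C2=CC(=O)[C@@](C)(O2)[C@@H]1OC(=O)CC(C)C | target

**Step count**

Total: 19 steps. Longest linear sequence: 14 steps (steps 1–5 or 6–10, then 11–19).

**Steps most likely to fail**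

Step 17 (proposed new method). Several processes could compete:
- oligomerisation during the macrocyclising S-alkylation;
- conjugate addition of thiocarboxylate or DBU to the methylene lactone;
- no thiirane formation, or sulfur not extruded;
- 6-endo opening of the epoxide at C9, or no closure at all;
- base-induced migration of the methacrylate from O8 to the freed O9.

Fallback, with known reaction types only: starting again from 23, the cascade is taken apart into three isolated operations.
- 23 is added slowly to DBU in MeCN and thiolactone 25 is isolated.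
- A classical Eschenmoser sulfide contraction (LiOTf, i-Pr2NEt, P(OEt)3, MeCN, 60 °C) gives macrocyclic diketone 26, isolated as its enol.
- The furanone is closed under Brønsted-acid activation of the epoxide (camphorsulfonic acid, CH2Cl2, 0 °C), where the neutral enol attacks the activated tertiary C10 with inversion and no alkoxide is formed at O9.

This rejoins the route at 27. It makes no compound outside the list (entry F0).

Step 11. The aldehyde could be attacked on the other face, for example through chelation of the epoxide and carbonyl oxygens by indium, or the diastereomer ratio could be low.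

Fallback: if the coupling of 8 and 15 delivers mainly the threo epoxy alcohol, the 8S alcohol F1, the inversion is dropped. F1 is acylated with retention (methacrylic anhydride, DMAP, Et3N, CH2Cl2), which reaches 18 directly. A mixture of 16 and F1 would be separated and each epimer taken to 18 by its own esterification.

Step 13. The vinyl- or acylpalladium intermediate could be intercepted by the nearby α-methylene lactone (Heck-type cyclisation), or the methacrylate could be lost under the aqueous amine conditions.

Fallback without acylpalladium chemistry: from 18, Stille coupling with (tributylstannyl)methanol (Pd(PPh3)4, toluene, 80 °C) gives the (E)-allylic alcohol F2. MnO2 oxidation (CH2Cl2, rt) gives the (Z)-enal F3. Pinnick oxidation (NaClO2, NaH2PO4, 2-methylbut-2-ene, t-BuOH/H2O) then returns to acid 19.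

Further compounds
F0 | step 17 | none | none
F1 | step 11 | C8 epimer of 16 (8S alcohol, threo to the epoxide); 6S,7R,8S,9R,10R | I/C(CO[Si](C)(C)C(C)(C)C)=C\[C@H]1OC(=O)C(=C)[C@@H]1[C@H](O)[C@H]2O[C@@]2(C)C(O[Si](CC)(CC)CC)CCl
F2 | step 13 | (E)-allylic alcohol: iodide of 18 replaced by CH2OH (cis to C6); 6R,7S,8S,9R,10R | OC/C(CO[Si](C)(C)C(C)(C)C)=C\[C@H]1OC(=O)C(=C)[C@@H]1[C@H](OC(=O)C(C)=C)[C@H]2O[C@@]2(C)C(O[Si](CC)(CC)CC)CCl
F3 | step 13 | (Z)-enal: iodide of 18 replaced by CHO (cis to C6); 6R,7S,8S,9R,10R | O=C/C(CO[Si](C)(C)C(C)(C)C)=C\[C@H]1OC(=O)C(=C)[C@@H]1[C@H](OC(=O)C(C)=C)[C@H]2O[C@@]2(C)C(O[Si](CC)(CC)CC)CCl
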